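The runs are calculated for substances that don't exist; the scatter is artificial.

Take 31.7% of target at 80.0 s in the winter run, and square the time. Target in that run grows roughly with the square of time, so one number describes the rise.

| flask | starting material | second substrate | precatalyst | remark |
|---|---|---|---|---|
| winter | 0.18 M | 2 equiv | 0.0018 mol% | the very flask that is asked about, followed so far |
| flask | 0.18 M | 2.00 equiv | 0.0018 mol% |  |
- winter (time / s: target / %, starting material / %): 15.0: 1.5, 97.7; 30.0: 6.1, 95.7; 40.0: 8.6, 90.0; 60.0: 18.9, 81.2; 80.0: 31.7, 70.2

(standard deviation of a reading: 1 percentage point)
1. factor on the rate of making target when 20% of the starting material are converted if second substrate is charged twice over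
2. factor on the rate when 20% of the starting material are converted if precatalyst is charged at 2.0 × 10⁻⁴ mol% instead
- no earlier run changes the charge of second substrate; that part of a forecast is a guess
- no earlier run changes the charge of precatalyst; that part of a forecast is a guess

Define the rise time as the time to reach 20% conversion on that square law. Reckon it from the last reading:

rise time = 80.0 s × √(20% / 31.7%) = 63.5 s

The reading at 60.0 s gives 61.7 s. Now draw the curve. It starts nearly flat, with 1.5% at 15.0 s. On that law, target crosses starting material at about 100 s. The two readings at 80.0 s sum to 102%, so expect a level at the full charge. The square law reaches that level at 142 s, so expect the knee before then.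

If enzyme grows in step with time and loading, the rise time goes with one over the root of the loading, and the rate at fixed conversion goes with the root. My factor for less precatalyst is then:

√(2.0 × 10⁻⁴ mol% / 0.0018 mol%) = 0.333

For second substrate, I have a guess and no reckoning. The forecast gives 1.4 and 0.33, on “active catalyst growing roughly linearly with time”.

The flask gives 0.900 and 0.241, and reaches 20% conversion at 1.02 min.

    complex B → enzyme + second product (k = 1110 s⁻¹)
    starting material + enzyme ⇌ complex A (K = 220 M⁻¹, k = 40800 M⁻¹ s⁻¹)
    second substrate + enzyme ⇌ complex B (K = 63.0 M⁻¹, k = 75900 M⁻¹ s⁻¹)
    second substrate ⇌ dormant form (K = 9.05, k = 0.211 s⁻¹)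
    complex A → enzyme + target (k = 1420 s⁻¹)
    precatalyst → enzyme (k = 0.00740 s⁻¹)

Set the rise time against 2.96 s, the relaxation half-life of second substrate and dormant form: it is 21.5 times longer. By 0.400 min free second substrate already stands at 10.1% of its charge. On the square law, the flask with less precatalyst takes 191 s, longer still. A run without the exchange of second substrate with dormant form, at 20% conversion, goes at 0.591 times the actual rate.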